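## Retrosynthetic overview

1. Numbering (germacrane): ring C1(OH)–C2H2–C3H2–C4(Me)–C5 (epoxide)–C6(O-lactone)–C7–C8(OTig)–C9=C10(Me); C11, C12, C13 = butenolide α-carbon, lactone C=O, CH2OH.
2. Late stage: C1=O → (1R)-OH (CBS); E-C4=C5 → epoxide (Shi); butenolide by oxidative lactonisation of O6 onto C12, then 1,3-shift of the tertiary C7–OH to C13; tiglate on O8.
3. Ten-membered carbocycle ⇐ twelve-membered β-keto lactone [C1(=O)–C2–C(=O)–O–C3…C10] by Pd-catalysed loss of CO2. Enabling feature: C2–C3 is the only CH2–CH2 bond of the carbocycle, with C2 α to the C1 carbonyl and C3 allylic to E-C4=C5, so the ring can first be closed through an ester and the CO2 link then extruded.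
4. Twelve-membered lactone ⇐ acylketene lactonisation of a seco hydroxy β-keto ester; (Z)-C9=C10 from a Stork–Zhao vinyl iodide (Negishi acylation); (E)-C4=C5 from a stabilised Wittig reaction.
5. C6, C8 and the temporary C7 carbinol come from diacetone-D-glucose; ring order: 12-membered lactone → 10-membered carbocycle → butenolide → epoxide.

Key step: step 13

Abbreviations: TBDPS = tert-butyldiphenylsilyl, TBS = tert-butyldimethylsilyl, Tig = (E)-2-methylbut-2-enoyl. Locants C1–C13 in names of open-chain and macrocyclic compounds are the target numbering of line 1.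

## Route

Step 1
Reactants: 1 2-bromoprop-2-en-1-ol
Product: 2 tert-butyl[(2-bromoprop-2-en-1-yl)oxy]diphenylsilane
Conditions: TBDPSCl, imidazole, CH2Cl2, 0 °C → rt
Reagents that add atoms: tert-butyl(chloro)diphenylsilane, CC(C)(C)[Si](Cl)(c1ccccc1)c1ccccc1
Why: Imidazole-mediated silylation of a primary alcohol; the TBDPS ether should survive every acidic and basic step up to step 16.

Step 2
Reactants: 3 1,2:5,6-di-O-isopropylidene-α-D-glucofuranose
Product: 4 1,2:5,6-di-O-isopropylidene-α-D-ribo-hexofuranos-3-ulose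
Conditions: Dess–Martin periodinane, NaHCO3, CH2Cl2, rt
Reagents that add atoms: none
Why: Dess–Martin oxidation of the only free (secondary) hydroxyl should give the 3-ulose without touching the two acetals.

Step 3
Reactants: 2 vinyl bromide; 4 3-ulose
Product: 6 3-C-[3-(TBDPS-oxy)prop-1-en-2-yl]-1,2:5,6-di-O-isopropylidene-α-D-allofuranose, via vinyllithium 5 (not isolated)
Conditions: 2, t-BuLi (2 equiv), Et2O, −78 °C; then 4, THF, −78 → −40 °C; H2O
Reagents that add atoms: none
Why: Br/Li exchange followed by 1,2-addition of the vinyllithium to the ketone, which should occur from the convex β-face anti to the 1,2-acetonide, so that the new tertiary hydroxyl (C7) is cis to O-2 (allo), as step 7 requires.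

Step 4
Reactants: 6 allofuranose diacetonide
Product: 8 3-C-[3-(TBDPS-oxy)prop-1-en-2-yl]-1,2-O-isopropylidene-α-D-ribo-pentodialdo-1,4-furanose, via glycol 7 (not isolated)
Conditions: H5IO6 (1.3 equiv), EtOAc, rt
Reagents that add atoms: none
Why: Periodic acid in ethyl acetate should hydrolyse only the terminal 5,6-acetonide and cleave the resulting glycol (Malaprade reaction) to the C5 aldehyde, leaving the adjacent stereocentre (C6) untouched.

Step 5
Reactants: 8 aldehyde
Product: 9 ethyl (E)-3-C-[3-(TBDPS-oxy)prop-1-en-2-yl]-5,6-dideoxy-1,2-O-isopropylidene-6-C-methyl-α-D-ribo-hept-5-enofuranuronate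
Conditions: Ph3P=C(CH3)CO2Et, CH2Cl2, rt → 40 °C
Reagents that add atoms: ethyl 2-(triphenyl-λ5-phosphanylidene)propanoate, CCOC(=O)C(C)=P(c1ccccc1)(c1ccccc1)c1ccccc1
Why: Wittig olefination with the stabilised α-methyl ylide should give the (E)-trisubstituted enoate (C4=C5) under the usual thermodynamic control.

Step 6
Reactants: 9 enoate
Product: 10 (E)-3-C-[3-(TBDPS-oxy)prop-1-en-2-yl]-5,6-dideoxy-1,2-O-isopropylidene-6-C-methyl-α-D-ribo-hept-5-enofuranose
Conditions: DIBAL-H (4 equiv), CH2Cl2, −78 °C; Rochelle salt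
Reagents that add atoms: none
Why: DIBAL-H 1,2-reduction of the conjugated ester to the primary allylic alcohol (C3–OH), the later allyl partner of the key step.

Step 7
Reactants: 10 allylic alcohol (1,2-acetonide)
Product: 11 (E)-3-C-[3-(TBDPS-oxy)prop-1-en-2-yl]-5,6-dideoxy-2,3-O-isopropylidene-6-C-methyl-D-ribo-hept-5-enofuranose (lactol, anomeric mixture)
Conditions: acetone, CSA (10 mol %), rt; Et3N
Reagents that add atoms: none
Why: Acid-catalysed trans-ketalisation under thermodynamic control should move the isopropylidene group from O-1/O-2 to the cis-disposed O-2/O-3 (ribo-type 2,3-acetonide), which frees the lactol and masks O8 together with the tertiary O7.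

Step 8
Reactants: 11 lactol
Product: 12 open-chain (4E,9Z)-vinyl iodide diol: 3-OH, 4-methyl, (6R)-6-OH, (7R,8S)-7,8-O-isopropylidene, C7 bearing CH2=C(CH2OTBDPS)–, 10-iodo-10-methyl (I cis to C8)
Conditions: EtPPh3I, n-BuLi, THF; I2, −78 °C; NaHMDS, −20 °C; then 11, −78 → −20 °C (excess ylide)
Reagents that add atoms: ethyltriphenylphosphonium iodide, CC[P+](c1ccccc1)(c1ccccc1)c1ccccc1.[I-]; iodine, II
Why: Stork–Zhao–Wittig olefination of the lactol through its hydroxy-aldehyde form should give the (Z)-vinyl iodide via the kinetic cis-oxaphosphetane, and ring opening releases O6 as the only free secondary hydroxyl, which differentiates it from O8.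

Step 9
Reactants: 12 vinyl iodide diol
Product: 13 3,6-bis-O-TBS ether of 12 [(6R,7S,8S)]
Conditions: TBSOTf, 2,6-lutidine, CH2Cl2, −78 → 0 °C
Reagents that add atoms: tert-butyldimethylsilyl triflate, CC(C)(C)[Si](C)(C)OS(=O)(=O)C(F)(F)F
Why: Triflate-mediated silylation should cap the primary C3 and the hindered secondary C6 hydroxyls, the only free hydroxyls present.

Step 10
Reactants: 13 bis-silyl vinyl iodide
Product: 16 methyl (Z)-β-keto ester: C10 carries C1(=O)–C2H2–CO2Me in place of iodine, via vinyllithium 14 (not isolated), via vinylzinc chloride 15 (not isolated)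
Conditions: t-BuLi (2.1 equiv), Et2O, −78 °C; ZnCl2, THF, −78 → 0 °C; Pd(PPh3)4 (5 mol %), ClC(O)CH2CO2Me, 0 °C → rt
Reagents that add atoms: methyl 3-chloro-3-oxopropanoate (methyl malonyl chloride), COC(=O)CC(Cl)=O
Why: I/Li exchange with retention of alkene geometry, transmetalation to zinc and Pd-catalysed Negishi acylation should give the (Z)-α-methyl enone β-keto ester, which cannot cyclise to a furan because O8 is ketal-protected.

Step 11
Reactants: 16 β-keto ester
Product: 17 seco hydroxy β-keto ester (free C3–OH; 6-OTBS, 7,8-acetonide and TBDPS ether retained)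
Conditions: HF·pyridine, pyridine, THF, 0 °C
Reagents that add atoms: none
Why: Buffered HF·pyridine should cleave the primary allylic TBS ether much faster than the hindered secondary TBS and the primary TBDPS ethers.

Step 12
Reactants: 17 seco hydroxy β-keto ester
Product: 19 twelve-membered β-keto lactone [ring C1(=O)–C2–C(=O)–O–C3–C4(Me)=C5–C6–C7–C8–C9=C10(Me); (4E,9Z)], via acylketene 18 (not isolated)
Conditions: xylenes, 5 Å MS, 140 °C, slow addition (final 1 mM)
Reagents that add atoms: none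
Why: Thermal loss of methanol from the β-keto ester should give an acylketene that is trapped by the only free hydroxyl (C3–OH) at high dilution (acylketene macrolactonisation), the sieves removing methanol.

Step 13
Reactants: 19 twelve-membered β-keto lactone
Product: 20 (4E,9Z)-6-(TBS-oxy)-7,8-O-isopropylidene-4,10-dimethyl-7-[3-(TBDPS-oxy)prop-1-en-2-yl]cyclodeca-4,9-dien-1-one [(6R,7S,8S)]
Conditions: Pd2(dba)3 (5 mol %), PPh3 (20 mol %), THF (2 mM), 25 → 50 °C
Reagents that add atoms: none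
Why: Proposed new method: Pd(0) should ionise the primary allylic C3–O bond of 19 to an η3-allyl (C3–C4–C5) palladium cation paired with its own β-keto carboxylate, which loses CO2 to the C1–C2 enolate; recombination at the unhindered terminus C3 then contracts the twelve-membered lactone by two atoms to the ten-membered carbocycle, the closest known reaction being the Tsuji–Trost decarboxylative allylation of allyl β-keto esters together with Pd-catalysed macrocyclisation of β-keto esters onto allylic esters. The ring closes by 10-endo attack on the allyl unit, the alternative 8-exo attack at C5 being disfavoured by the C6 substituent. No stereocentre is formed, and the E geometry of C4=C5 should be kept because the syn η3-allyl is alkylated faster than it isomerises. Chemoselectivity is secured because O6 and O8 are a silyl ether and a ketal oxygen, which Pd(0) does not ionise, and because the ion pair is intramolecular, which favours ring closure over oligomerisation at high dilution.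

Step 14
Reactants: 20 cyclodecadienone acetonide
Product: 21 7,8-diol of 20 [(6R,7S,8S); tertiary 7-OH, secondary 8-OH]
Conditions: AcOH/H2O 4:1, 40 °C
Reagents that add atoms: none
Why: Mild aqueous acid hydrolysis of the dioxolane should spare the hindered secondary TBS and the primary TBDPS ethers.

Step 15
Reactants: 21 diol
Product: 22 8-O-tigloyl ester of 21
Conditions: tigloyl chloride, Et3N, DMAP (cat.), CH2Cl2, 0 °C → rt
Reagents that add atoms: (E)-2-methylbut-2-enoyl chloride (tigloyl chloride), C/C=C(\C)C(Cl)=O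
Why: DMAP-catalysed acylation should take place only at the secondary allylic C8 hydroxyl, the tertiary C7 hydroxyl being unreactive, and is placed after the palladium step so that no second allylic ester is present there.

Step 16
Reactants: 22 tiglate
Product: 23 triol: (4E,9Z)-6,7-dihydroxy-7-(3-hydroxyprop-1-en-2-yl)-4,10-dimethyl-8-(tigloyloxy)cyclodeca-4,9-dien-1-one [(6R,7R,8S)]
Conditions: HF·pyridine (excess), THF, rt
Reagents that add atoms: none
Why: Fluoride-mediated cleavage of both remaining silyl ethers under mildly acidic conditions that the tiglate and the enone tolerate.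

Step 17
Reactants: 23 triol
Product: 25 α-methylene-β-hydroxy-γ-lactone [O6–C12(=O)–C11(=C13H2)–C7(OH); (6R,7R,8S)], via lactol 24 (not isolated)
Conditions: TEMPO (20 mol %), PhI(OAc)2 (2.5 equiv), CH2Cl2, rt
Reagents that add atoms: none
Why: TEMPO/PhI(OAc)2 oxidative lactonisation: the primary allylic alcohol is oxidised to the aldehyde, which closes to the five-membered lactol with the C6 hydroxyl and is oxidised on to the lactone, O8 being acylated so that only the 12,6-lactone can form.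

Step 18
Reactants: 25 α-methylene-β-hydroxy lactone
Product: 26 (4E,9Z)-13-hydroxy-1-oxo-8-(tigloyloxy)germacra-4,7(11),9-trien-12,6-olide [(6R,8S)]
Conditions: Re2O7 (5 mol %), CH2Cl2, 0 °C → rt
Reagents that add atoms: none
Why: Perrhenate-catalysed 1,3-transposition of the tertiary allylic alcohol ([3,3] shift of the allyl perrhenate) should run towards the conjugated tetrasubstituted butenolide with a primary alcohol, the ring fixing the alkene geometry.

Step 19
Reactants: 26 trienolide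
Product: 27 (4R,5R,6S,8S)-4,5-epoxy-13-hydroxy-1-oxo-8-(tigloyloxy)germacra-7(11),9Z-dien-12,6-olide
Conditions: Shi ketone (D-fructose-derived, 30 mol %), Oxone, K2CO3, Bu4NHSO4, MeCN/DMM/aq. borate buffer, 0 °C
Reagents that add atoms: potassium peroxymonosulfate (Oxone), [K+].[O-]S(=O)(=O)OO
Why: Shi epoxidation is chemoselective for the only electron-rich alkene (E-C4=C5), and the D-fructose-derived dioxirane should deliver oxygen through the spiro transition state to give the (4R,5R)-trans-epoxide under reagent control.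

Step 20
Reactants: 27 epoxy ketone
Product: 28 (1R,4R,5R,6S,8S)-4,5-epoxy-1,13-dihydroxy-8-(tigloyloxy)germacra-7(11),9Z-dien-12,6-olide (CNP0167056.1)
Conditions: (S)-Me-CBS (1 equiv), BH3·SMe2, THF, −40 °C; MeOH
Reagents that add atoms: none
Why: Corey–Bakshi–Shibata 1,2-reduction of the enone, in which the (S)-oxazaborolidine treats the α-methylalkenyl side (C10) as the large group and should deliver hydride to give the (1R)-allylic alcohol.

## Compound list

1 | 2-bromoprop-2-en-1-ol | OCC(Br)=C | starting material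
2 | tert-butyl[(2-bromoprop-2-en-1-yl)oxy]diphenylsilane | C=C(Br)CO[Si](c1ccccc1)(c1ccccc1)C(C)(C)C | intermediate
3 | 1,2:5,6-di-O-isopropylidene-α-D-glucofuranose | O[C@@H]1[C@H]2OC(C)(C)O[C@H]2O[C@@H]1[C@H]1COC(C)(C)O1 | starting material
4 | 1,2:5,6-di-O-isopropylidene-α-D-ribo-hexofuranos-3-ulose | O=C1[C@H]2OC(C)(C)O[C@H]2O[C@@H]1[C@H]1COC(C)(C)O1 | intermediate
5 | [3-(TBDPS-oxy)prop-1-en-2-yl]lithium | [Li]C(=C)CO[Si](c1ccccc1)(c1ccccc1)C(C)(C)C | intermediate
6 | 3-C-[3-(TBDPS-oxy)prop-1-en-2-yl]-1,2:5,6-di-O-isopropylidene-α-D-allofuranose | O[C@@]1(C(=C)CO[Si](c3ccccc3)(c3ccccc3)C(C)(C)C)[C@H]2OC(C)(C)O[C@H]2O[C@@H]1[C@H]1COC(C)(C)O1 | intermediate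
7 | 3-C-[3-(TBDPS-oxy)prop-1-en-2-yl]-1,2-O-isopropylidene-α-D-allofuranose | O[C@@]1(C(=C)CO[Si](c3ccccc3)(c3ccccc3)C(C)(C)C)[C@H]2OC(C)(C)O[C@H]2O[C@@H]1[C@H](O)CO | intermediate
8 | 3-C-[3-(TBDPS-oxy)prop-1-en-2-yl]-1,2-O-isopropylidene-α-D-ribo-pentodialdo-1,4-furanose | O[C@@]1(C(=C)CO[Si](c3ccccc3)(c3ccccc3)C(C)(C)C)[C@H]2OC(C)(C)O[C@H]2O[C@@H]1C=O | intermediate
9 | ethyl (E)-3-C-[3-(TBDPS-oxy)prop-1-en-2-yl]-5,6-dideoxy-1,2-O-isopropylidene-6-C-methyl-α-D-ribo-hept-5-enofuranuronate | O[C@@]1(C(=C)CO[Si](c3ccccc3)(c3ccccc3)C(C)(C)C)[C@H]2OC(C)(C)O[C@H]2O[C@@H]1/C=C(\C)C(=O)OCC | intermediate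
10 | (E)-3-C-[3-(TBDPS-oxy)prop-1-en-2-yl]-5,6-dideoxy-1,2-O-isopropylidene-6-C-methyl-α-D-ribo-hept-5-enofuranose | O[C@@]1(C(=C)CO[Si](c3ccccc3)(c3ccccc3)C(C)(C)C)[C@H]2OC(C)(C)O[C@H]2O[C@@H]1/C=C(\C)CO | intermediate
11 | (E)-3-C-[3-(TBDPS-oxy)prop-1-en-2-yl]-5,6-dideoxy-2,3-O-isopropylidene-6-C-methyl-D-ribo-hept-5-enofuranose (lactol) | OC1O[C@H](/C=C(\C)CO)[C@@]2(C(=C)CO[Si](c3ccccc3)(c3ccccc3)C(C)(C)C)OC(C)(C)O[C@@H]12 | intermediate
12 | open-chain (4E,9Z)-vinyl iodide diol, (6R,7R,8S): 3-OH, 6-OH, 7,8-O-isopropylidene, 7-[3-(TBDPS-oxy)prop-1-en-2-yl], 10-iodo | C/C(I)=C/[C@@H]1OC(C)(C)O[C@]1(C(=C)CO[Si](c2ccccc2)(c2ccccc2)C(C)(C)C)[C@H](O)/C=C(\C)CO | intermediate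
13 | 3,6-bis-O-TBS ether of 12, (6R,7S,8S) | C/C(I)=C/[C@@H]1OC(C)(C)O[C@]1(C(=C)CO[Si](c2ccccc2)(c2ccccc2)C(C)(C)C)[C@H](O[Si](C)(C)C(C)(C)C)/C=C(\C)CO[Si](C)(C)C(C)(C)C | intermediate
14 | C10 vinyllithium from 13 | C/C([Li])=C/[C@@H]1OC(C)(C)O[C@]1(C(=C)CO[Si](c2ccccc2)(c2ccccc2)C(C)(C)C)[C@H](O[Si](C)(C)C(C)(C)C)/C=C(\C)CO[Si](C)(C)C(C)(C)C | intermediate
15 | C10 vinylzinc chloride from 13 | C/C([Zn]Cl)=C/[C@@H]1OC(C)(C)O[C@]1(C(=C)CO[Si](c2ccccc2)(c2ccccc2)C(C)(C)C)[C@H](O[Si](C)(C)C(C)(C)C)/C=C(\C)CO[Si](C)(C)C(C)(C)C | intermediate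
16 | methyl (Z)-β-keto ester, 3,6-bis-O-TBS, (6R,7S,8S) | C/C(C(=O)CC(=O)OC)=C/[C@@H]1OC(C)(C)O[C@]1(C(=C)CO[Si](c2ccccc2)(c2ccccc2)C(C)(C)C)[C@H](O[Si](C)(C)C(C)(C)C)/C=C(\C)CO[Si](C)(C)C(C)(C)C | intermediate
17 | seco hydroxy β-keto ester (free 3-OH), (6R,7S,8S) | C/C(C(=O)CC(=O)OC)=C/[C@@H]1OC(C)(C)O[C@]1(C(=C)CO[Si](c2ccccc2)(c2ccccc2)C(C)(C)C)[C@H](O[Si](C)(C)C(C)(C)C)/C=C(\C)CO | intermediate
18 | acylketene from 17 | C/C(C(=O)C=C=O)=C/[C@@H]1OC(C)(C)O[C@]1(C(=C)CO[Si](c2ccccc2)(c2ccccc2)C(C)(C)C)[C@H](O[Si](C)(C)C(C)(C)C)/C=C(\C)CO | intermediate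
19 | twelve-membered (4E,9Z)-β-keto lactone, (6R,7S,8S) | C/C1=C/[C@@H]2OC(C)(C)O[C@]2(C(=C)CO[Si](c3ccccc3)(c3ccccc3)C(C)(C)C)[C@H](O[Si](C)(C)C(C)(C)C)/C=C(\C)COC(=O)CC1=O | intermediate
20 | (4E,9Z)-6-(TBS-oxy)-7,8-O-isopropylidene-4,10-dimethyl-7-[3-(TBDPS-oxy)prop-1-en-2-yl]cyclodeca-4,9-dien-1-one, (6R,7S,8S) | C/C1=C/[C@@H]2OC(C)(C)O[C@]2(C(=C)CO[Si](c3ccccc3)(c3ccccc3)C(C)(C)C)[C@H](O[Si](C)(C)C(C)(C)C)/C=C(\C)CCC1=O | intermediate
21 | 7,8-diol of 20, (6R,7S,8S) | C/C1=C/[C@H](O)[C@@](O)(C(=C)CO[Si](c2ccccc2)(c2ccccc2)C(C)(C)C)[C@H](O[Si](C)(C)C(C)(C)C)/C=C(\C)CCC1=O | intermediate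
22 | 8-O-tigloyl ester of 21, (6R,7S,8S) | C/C1=C/[C@H](OC(=O)/C(C)=C/C)[C@@](O)(C(=C)CO[Si](c2ccccc2)(c2ccccc2)C(C)(C)C)[C@H](O[Si](C)(C)C(C)(C)C)/C=C(\C)CCC1=O | intermediate
23 | (4E,9Z)-6,7-dihydroxy-7-(3-hydroxyprop-1-en-2-yl)-4,10-dimethyl-8-(tigloyloxy)cyclodeca-4,9-dien-1-one, (6R,7R,8S) | C/C1=C/[C@H](OC(=O)/C(C)=C/C)[C@@](O)(C(=C)CO)[C@H](O)/C=C(\C)CCC1=O | intermediate
24 | lactol (C12 hemiacetal with O6) | C/C1=C/[C@H](OC(=O)/C(C)=C/C)[C@@]2(O)C(=C)C(O)O[C@@H]2/C=C(\C)CCC1=O | intermediate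
25 | α-methylene-β-hydroxy-γ-lactone (7-hydroxy-11(13)-en-12,6-olide), (6R,7R,8S) | C/C1=C/[C@H](OC(=O)/C(C)=C/C)[C@@]2(O)C(=C)C(=O)O[C@@H]2/C=C(\C)CCC1=O | intermediate
26 | (4E,9Z)-13-hydroxy-1-oxo-8-(tigloyloxy)germacra-4,7(11),9-trien-12,6-olide, (6R,8S) | C/C=C(\C)C(=O)O[C@H]1/C=C(/C)C(=O)CC/C(C)=C/[C@H]2OC(=O)C(CO)=C12 | intermediate
27 | (4R,5R,6S,8S)-4,5-epoxy-13-hydroxy-1-oxo-8-(tigloyloxy)germacra-7(11),9Z-dien-12,6-olide | C/C=C(\C)C(=O)O[C@H]1/C=C(/C)C(=O)CC[C@@]2(C)O[C@@H]2[C@H]2OC(=O)C(CO)=C12 | intermediate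
28 | (1R,4R,5R,6S,8S)-4,5-epoxy-1,13-dihydroxy-8-(tigloyloxy)germacra-7(11),9Z-dien-12,6-olide | C/C=C(\C)C(=O)O[C@H]1/C=C(/C)[C@H](O)CC[C@@]2(C)O[C@@H]2[C@H]2OC(=O)C(CO)=C12 | target

## Step count and risks

Total step count: 20. Longest linear sequence: 19 steps (steps 2–20, from diacetone-D-glucose).

Steps most likely to fail:

1. Step 13 (proposed new method). Protodecarboxylation of the intermediate enolate, β-hydride elimination of the η3-allyl to a 1,3-diene, attack at the substituted allyl terminus, or oligomerisation may outrun closure of the strained ten-membered ring. Fallback with known chemistry: starting from 17, the allylic alcohol is converted with methyl chloroformate and pyridine into the allylic methyl carbonate F1. Pd(PPh3)4 in THF at high dilution (the carbonate supplies methoxide as internal base) should then close the carbocycle directly by Tsuji–Trost alkylation of the β-keto ester, giving the 2-methoxycarbonyl cyclodecadienone F2. Krapcho demethoxycarbonylation (LiCl, wet DMSO, 120 °C) brings the material back to 20.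

2. Step 7. The acetal migration may stop at an equilibrium mixture, or the acid may ionise the tertiary allylic alcohol instead. Fallback: starting from 10, thiophenol and BF3·OEt2 open the 1,2-acetonide to the phenyl 1-thiofuranoside diol F3. 2,2-Dimethoxypropane with PPTS then places the isopropylidene group on the cis O-2/O-3 diol to give thioglycoside acetonide F4. Hydrolysis of the thioglycoside with AgNO3 and 2,6-lutidine in aqueous THF returns to 11.

3. Step 19. The conformational bias of the macrocycle may override the chiral ketone and give poor facial selectivity, or the hindered ring alkene may react slowly. Fallback: starting from 26, epoxidation with mCPBA and NaHCO3 in CH2Cl2 at low temperature relies on peripheral attack on the preferred conformer (substrate control instead of reagent control), with separation of the epimers, and returns to 27.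

Further compounds
F1 | step 13 | allylic methyl carbonate of 17 (C3–O–CO2Me) | C/C(C(=O)CC(=O)OC)=C/[C@@H]1OC(C)(C)O[C@]1(C(=C)CO[Si](c2ccccc2)(c2ccccc2)C(C)(C)C)[C@H](O[Si](C)(C)C(C)(C)C)/C=C(\C)COC(=O)OC
F2 | step 13 | 2-methoxycarbonyl derivative of 20 (C2 epimers) | C/C1=C/[C@@H]2OC(C)(C)O[C@]2(C(=C)CO[Si](c3ccccc3)(c3ccccc3)C(C)(C)C)[C@H](O[Si](C)(C)C(C)(C)C)/C=C(\C)CC(C(=O)OC)C1=O
F3 | step 7 | phenyl (E)-3-C-[3-(TBDPS-oxy)prop-1-en-2-yl]-5,6-dideoxy-6-C-methyl-1-thio-D-ribo-hept-5-enofuranoside | OC/C(C)=C/[C@H]1OC(Sc2ccccc2)[C@H](O)[C@@]1(O)C(=C)CO[Si](c2ccccc2)(c2ccccc2)C(C)(C)C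
F4 | step 7 | 2,3-O-isopropylidene derivative of F3 | OC/C(C)=C/[C@H]1OC(Sc2ccccc2)[C@@H]2OC(C)(C)O[C@]12C(=C)CO[Si](c2ccccc2)(c2ccccc2)C(C)(C)C
F0 | step 19 | none | none
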